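**Strategy.** Everything rests on a (3+3) disconnection of the cyclohexane-1,3-dione ring (ring A; C1 ketone, C2, C3 enol, C4 methoxy carbon, C5, C6). A single Michael–Claisen cascade joins the kinetic methyl enolate of a cyclopentenyl butanone to a lactic-acid-derived 5-methylene-1,3-dioxolan-4-one: C6–C5 by conjugate addition, C2–C3 by Dieckmann closure, exploiting the 1,5-relationship of C1 and C3 through C6–C5–C4 and the 1,3-dicarbonyl array C1–C2–C3. The temporary acetal ring sets C4 and leaves as pivaldehyde. The ketone comes from a cis-fused lactone made by Stetter cyclisation of a linalool-derived butenolide and Negishi coupling with a (Z)-alkenylzinc.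

Key step: step 14

Assumption: (S)-(+)-linalool of high enantiomeric purity is taken as a purchasable chiral-pool material; it supplies the carbinol stereocentre of the cyclopentene.

**Route**

Step 1
Reactants: 1 4-methylpent-3-en-1-ol
Product: 2 4-methylpent-3-enal
Conditions: PhI(OAc)2, TEMPO (10 mol %), CH2Cl2, 0 to 23 °C; solution used directly
Reagents that add atoms: none
Why: Nitroxyl-catalysed (TEMPO) oxidation of the primary alcohol stops at the aldehyde under near-neutral conditions, so the β,γ-double bond should not move into conjugation.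

Step 2
Reactants: 3 ethyltriphenylphosphonium iodide; 2 4-methylpent-3-enal
Product: 5 (2Z)-2-iodo-6-methylhepta-2,5-diene, via (1-iodoethyl)triphenylphosphonium iodide 4 (not isolated)
Conditions: 3, n-BuLi, THF, −78 to 0 °C; I2, −78 °C; NaN(SiMe3)2, −78 °C; then 2, −78 to −20 °C
Reagents that add atoms: iodine, [I][I]
Why: Wittig olefination with the α-iodoethylidene ylide (Stork–Zhao-type iodo-olefination) should place iodine cis to the alkyl chain through the kinetically preferred cis-oxaphosphetane, which fixes the (Z)-trisubstituted geometry needed in the target.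

Step 3
Reactants: 6 (S)-lactic acid; 7 pivaldehyde
Product: 8 (2S,5S)-2-tert-butyl-5-methyl-1,3-dioxolan-4-one
Conditions: p-TsOH·H2O (cat.), H2SO4 (cat.), pentane, reflux, water separator; crystallisation from pentane at −78 °C
Reagents that add atoms: none
Why: Acid-catalysed acetalisation of the α-hydroxy acid gives the dioxolanone, the acetal centre forming cis to the C5 methyl group under thermodynamic control and being purified by crystallisation.

Step 4
Reactants: 8 (2S,5S)-2-tert-butyl-5-methyl-1,3-dioxolan-4-one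
Product: 10 (2S)-2-tert-butyl-5-methylidene-1,3-dioxolan-4-one, via bromodioxolanone 9 (not isolated)
Conditions: N-bromosuccinimide, AIBN (cat.), cyclohexane, reflux; then Et3N, Et2O, 0 to 23 °C
Reagents that add atoms: none
Why: Wohl–Ziegler radical bromination at the captodative C5–H followed by E2 dehydrobromination installs the exocyclic alkene while the acetal stereocentre C2 is untouched.

Step 5
Reactants: 11 (S)-linalool; 12 acryloyl chloride
Product: 13 (3S)-3,7-dimethylocta-1,6-dien-3-yl prop-2-enoate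
Conditions: n-BuLi, THF, −78 °C; then 12, −78 to 0 °C
Reagents that add atoms: none
Why: O-Acylation of the lithium alkoxide (esterification) overcomes the low reactivity of the tertiary allylic alcohol and does not touch the stereocentre.

Step 6
Reactants: 13 (3S)-3,7-dimethylocta-1,6-dien-3-yl prop-2-enoate
Product: 14 (3S)-3-methyl-6-oxohex-1-en-3-yl prop-2-enoate
Conditions: O3 (1 equiv), CH2Cl2–MeOH, −78 °C; then Me2S, −78 to 23 °C
Reagents that add atoms: ozone, [O-][O+]=O
Why: Ozonolysis with reductive work-up should cleave the electron-rich trisubstituted alkene much faster than the vinyl group next to the ester oxygen or the electron-poor acrylate.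

Step 7
Reactants: 14 (3S)-3-methyl-6-oxohex-1-en-3-yl prop-2-enoate
Product: 15 3-[(2S)-2-methyl-5-oxo-2,5-dihydrofuran-2-yl]propanal
Conditions: second-generation Grubbs catalyst RuCl2(=CHPh)(PCy3)(H2IMes) (5 mol %), CH2Cl2, 40 °C
Reagents that add atoms: none
Why: Ring-closing metathesis between the vinyl group and the acrylate closes the five-membered butenolide with loss of ethene, and the aldehyde is tolerated by the ruthenium carbene.

Step 8
Reactants: 15 3-[(2S)-2-methyl-5-oxo-2,5-dihydrofuran-2-yl]propanal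
Product: 16 (3aS,6aS)-6a-methyltetrahydro-2H-cyclopenta[b]furan-2,4(3H)-dione
Conditions: 2-(pentafluorophenyl)-6,7-dihydro-5H-pyrrolo[2,1-c][1,2,4]triazol-2-ium tetrafluoroborate (10 mol %), i-Pr2NEt (10 mol %), toluene, 23 °C
Reagents that add atoms: none
Why: Intramolecular Stetter reaction: the carbene-derived acyl anion equivalent adds 5-exo-trig to the butenolide β-carbon, and the new ring-fusion centre C3a can only form cis to the lactone oxygen on the quaternary carbon C6a, because a trans-fused bicyclo[3.3.0] lactone is too strained.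

Step 9
Reactants: 16 (3aS,6aS)-6a-methyltetrahydro-2H-cyclopenta[b]furan-2,4(3H)-dione
Product: 17 (3aS,6aS)-6a-methyl-2-oxo-3,3a,6,6a-tetrahydro-2H-cyclopenta[b]furan-4-yl trifluoromethanesulfonate
Conditions: KN(SiMe3)2, THF, −78 °C; then PhN(SO2CF3)2, −78 to −20 °C
Reagents that add atoms: N-phenylbis(trifluoromethanesulfonimide), O=S(=O)(N(c1ccccc1)S(=O)(=O)C(F)(F)F)C(F)(F)F
Why: Kinetic deprotonation at the less hindered C5 methylene and O-sulfonylation of the enolate (enol triflate formation) fix the C4=C5 double bond, and the bulky amide at low temperature avoids enolisation towards C3a, which would expel the lactone carboxylate.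

Step 10
Reactants: 5 (2Z)-2-iodo-6-methylhepta-2,5-diene; 17 (3aS,6aS)-6a-methyl-2-oxo-3,3a,6,6a-tetrahydro-2H-cyclopenta[b]furan-4-yl trifluoromethanesulfonate
Product: 19 (3aR,6aS)-6a-methyl-4-[(2Z)-6-methylhepta-2,5-dien-2-yl]-3,3a,6,6a-tetrahydro-2H-cyclopenta[b]furan-2-one, via alkenylzinc bromide 18 (not isolated)
Conditions: 5, t-BuLi (2 equiv), Et2O, −78 °C; ZnBr2, THF, −78 to 0 °C; then 17, Pd(PPh3)4 (5 mol %), THF, 23 °C
Reagents that add atoms: none
Why: Iodine–lithium exchange and transmetalation to zinc proceed with retention of alkene geometry, and Negishi cross-coupling with the enol triflate should give the diene with the (Z) configuration intact while the lactone is inert to the organozinc.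

Step 11
Reactants: 19 (3aR,6aS)-6a-methyl-4-[(2Z)-6-methylhepta-2,5-dien-2-yl]-3,3a,6,6a-tetrahydro-2H-cyclopenta[b]furan-2-one
Product: 20 (3aR,6aS)-6a-methyl-4-[(2Z)-6-methylhepta-2,5-dien-2-yl]-3,3a,6,6a-tetrahydro-2H-cyclopenta[b]furan-2-ol
Conditions: (i-Bu)2AlH (1.1 equiv), CH2Cl2, −78 °C; aq. KNaC4H4O6
Reagents that add atoms: none
Why: Partial reduction of the γ-lactone with (i-Bu)2AlH stops at the tetrahedral aluminium hemiacetal at low temperature, which gives the lactol (both anomers) on work-up.

Step 12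
Reactants: 21 triphenylphosphine; 22 1,1-dimethoxyethane
Product: 23 (1-methoxyethyl)triphenylphosphonium tetrafluoroborate
Conditions: HBF4·OEt2, CH2Cl2, 0 to 23 °C
Reagents that add atoms: tetrafluoroboric acid (diethyl etherate), [H+].F[B-](F)(F)F
Why: Acid-promoted ionisation of the acetal to an oxocarbenium ion and capture by the phosphine (phosphonium salt formation from an acetal) gives the α-methoxyalkyl phosphonium salt.

Step 13
Reactants: 20 (3aR,6aS)-6a-methyl-4-[(2Z)-6-methylhepta-2,5-dien-2-yl]-3,3a,6,6a-tetrahydro-2H-cyclopenta[b]furan-2-ol; 23 (1-methoxyethyl)triphenylphosphonium tetrafluoroborate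
Product: 26 4-[(1R,5S)-5-methyl-2-[(2Z)-6-methylhepta-2,5-dien-2-yl]-5-(triethylsilyloxy)cyclopent-2-en-1-yl]butan-2-one, via enol ether alcohol 24 (not isolated), via silylated enol ether 25 (not isolated)
Conditions: 23, KN(SiMe3)2, THF, −78 to −20 °C; 20, −78 to 0 °C; Et3SiCl, 0 °C; then 0.5 M aq. oxalic acid, THF, 0 °C
Reagents that add atoms: chlorotriethylsilane, CC[Si](Cl)(CC)CC; water, O
Why: Wittig olefination of the open hydroxy-aldehyde form of the lactol with the α-methoxyethylidene ylide gives a methyl enol ether, the tertiary alkoxide set free is silylated in the flask, and mild aqueous acid hydrolyses only the enol ether, which amounts to a one-carbon homologation to the methyl ketone.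

Step 14
Reactants: 26 4-[(1R,5S)-5-methyl-2-[(2Z)-6-methylhepta-2,5-dien-2-yl]-5-(triethylsilyloxy)cyclopent-2-en-1-yl]butan-2-one; 10 (2S)-2-tert-butyl-5-methylidene-1,3-dioxolan-4-one
Product: 28 (4S)-3,4-dihydroxy-2-{[(1R,5S)-5-methyl-2-[(2Z)-6-methylhepta-2,5-dien-2-yl]-5-(triethylsilyloxy)cyclopent-2-en-1-yl]methyl}cyclohex-2-en-1-one, via Michael adduct 27 (not isolated)
Conditions: LiN(iPr)2 (1.05 equiv), THF, −78 °C; 10, −78 to −20 °C; aq. NH4Cl (pH 4–5)
Reagents that add atoms: none
Why: Proposed new method: the kinetic lithium enolate at the methyl group of 26 should add in Michael fashion to the captodative exocyclic alkene of 10 (C6–C5 bond), the dioxolanone enolate is then protonated at C4 by 1,5-proton transfer from the ketone α-methylene, and the ketone enolate so regenerated attacks the acylal carbonyl in a Dieckmann (Claisen) condensation (C2–C3 bond), the expelled hemiacetal alkoxide collapsing to pivaldehyde and leaving the C4 hydroxyl. The closest known reaction type is the consecutive Michael–Claisen (3+3) annulation of ketones with acrylates to cyclohexane-1,3-diones, combined with conjugate additions to 2-tert-butyl-5-methylene-1,3-dioxolan-4-ones. Ring A closes in a 6-(enolexo)-exo-trig mode, the only productive one, since attack by the other α-carbon would give a four-membered ring. The new stereocentre C4 is controlled by the temporary acetal ring: the planar enolate is protonated on the face opposite to the tert-butyl group at C2 of the (2S)-dioxolanone, which is also the more stable cis arrangement and maps onto (4S). The step needs Michael attack from the methyl side of the ketone and 1,4- over 1,2-addition; the first is secured by kinetic deprotonation at −78 °C, the second by the soft enolate and the s-cis-locked acceptor, and formation of the stabilised dionate makes the sequence irreversible.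

Step 15
Reactants: 28 (4S)-3,4-dihydroxy-2-{[(1R,5S)-5-methyl-2-[(2Z)-6-methylhepta-2,5-dien-2-yl]-5-(triethylsilyloxy)cyclopent-2-en-1-yl]methyl}cyclohex-2-en-1-one
Product: 29 (4S)-3-hydroxy-4-methoxy-2-{[(1R,5S)-5-methyl-2-[(2Z)-6-methylhepta-2,5-dien-2-yl]-5-(triethylsilyloxy)cyclopent-2-en-1-yl]methyl}cyclohex-2-en-1-one
Conditions: NaH (2.2 equiv), THF–DMF, 0 °C; MeI (1.05 equiv), 0 °C; aq. NH4Cl
Reagents that add atoms: iodomethane, [CH3]I
Why: In the dianion the localised secondary alkoxide is far more basic and nucleophilic than the delocalised 1,3-dionate, so one equivalent of MeI should methylate it selectively (Williamson ether synthesis) without touching the C4 configuration.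

Step 16
Reactants: 29 (4S)-3-hydroxy-4-methoxy-2-{[(1R,5S)-5-methyl-2-[(2Z)-6-methylhepta-2,5-dien-2-yl]-5-(triethylsilyloxy)cyclopent-2-en-1-yl]methyl}cyclohex-2-en-1-one
Product: 30 (4S)-3-hydroxy-2-{[(1R,5S)-5-hydroxy-5-methyl-2-[(2Z)-6-methylhepta-2,5-dien-2-yl]cyclopent-2-en-1-yl]methyl}-4-methoxycyclohex-2-en-1-one
Conditions: HF·pyridine, pyridine, THF, 0 to 23 °C
Reagents that add atoms: none
Why: Fluoride-mediated cleavage of the triethylsilyl ether (desilylation) under pyridine buffering frees the tertiary alcohol without acid-induced cyclisation onto the enolised dione or the diene.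

**Compound list**

1 | 4-methylpent-3-en-1-ol | CC(C)=CCCO | starting material
2 | 4-methylpent-3-enal | CC(C)=CCC=O | intermediate
3 | ethyltriphenylphosphonium iodide | CC[P+](c1ccccc1)(c1ccccc1)c1ccccc1.[I-] | starting material
4 | (1-iodoethyl)triphenylphosphonium iodide | CC(I)[P+](c1ccccc1)(c1ccccc1)c1ccccc1.[I-] | intermediate
5 | (2Z)-2-iodo-6-methylhepta-2,5-diene | I/C(C)=C\CC=C(C)C | intermediate
6 | (S)-lactic acid, (2S)-2-hydroxypropanoic acid | C[C@H](O)C(=O)O | starting material
7 | pivaldehyde, 2,2-dimethylpropanal | CC(C)(C)C=O | starting material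
8 | (2S,5S)-2-tert-butyl-5-methyl-1,3-dioxolan-4-one | C[C@@H]1O[C@H](C(C)(C)C)OC1=O | intermediate
9 | (2R,5R)-5-bromo-2-tert-butyl-5-methyl-1,3-dioxolan-4-one (bromine trans to tert-butyl) | C[C@]1(Br)O[C@H](C(C)(C)C)OC1=O | intermediate
10 | (2S)-2-tert-butyl-5-methylidene-1,3-dioxolan-4-one | C=C1O[C@H](C(C)(C)C)OC1=O | intermediate
11 | (S)-linalool, (3S)-3,7-dimethylocta-1,6-dien-3-ol | CC(C)=CCC[C@](C=C)(C)O | starting material
12 | acryloyl chloride | C=CC(=O)Cl | starting material
13 | (3S)-3,7-dimethylocta-1,6-dien-3-yl prop-2-enoate | CC(C)=CCC[C@](C=C)(C)OC(=O)C=C | intermediate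
14 | (3S)-3-methyl-6-oxohex-1-en-3-yl prop-2-enoate | O=CCC[C@](C=C)(C)OC(=O)C=C | intermediate
15 | 3-[(2S)-2-methyl-5-oxo-2,5-dihydrofuran-2-yl]propanal | O=CCC[C@]1(C)OC(=O)C=C1 | intermediate
16 | (3aS,6aS)-6a-methyltetrahydro-2H-cyclopenta[b]furan-2,4(3H)-dione | O=C1C[C@@H]2C(=O)CC[C@]2(C)O1 | intermediate
17 | (3aS,6aS)-6a-methyl-2-oxo-3,3a,6,6a-tetrahydro-2H-cyclopenta[b]furan-4-yl trifluoromethanesulfonate | O=C1C[C@@H]2C(OS(=O)(=O)C(F)(F)F)=CC[C@]2(C)O1 | intermediate
18 | bromo[(2Z)-6-methylhepta-2,5-dien-2-yl]zinc | Br[Zn]/C(C)=C\CC=C(C)C | intermediate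
19 | (3aR,6aS)-6a-methyl-4-[(2Z)-6-methylhepta-2,5-dien-2-yl]-3,3a,6,6a-tetrahydro-2H-cyclopenta[b]furan-2-one | O=C1C[C@@H]2C(/C(C)=C\CC=C(C)C)=CC[C@]2(C)O1 | intermediate
20 | (3aR,6aS)-6a-methyl-4-[(2Z)-6-methylhepta-2,5-dien-2-yl]-3,3a,6,6a-tetrahydro-2H-cyclopenta[b]furan-2-ol (both anomers) | OC1C[C@@H]2C(/C(C)=C\CC=C(C)C)=CC[C@]2(C)O1 | intermediate
21 | triphenylphosphine | c1ccc(cc1)P(c1ccccc1)c1ccccc1 | starting material
22 | 1,1-dimethoxyethane | COC(C)OC | starting material
23 | (1-methoxyethyl)triphenylphosphonium tetrafluoroborate | COC(C)[P+](c1ccccc1)(c1ccccc1)c1ccccc1.F[B-](F)(F)F | intermediate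
24 | (1S,2R)-2-(3-methoxybut-2-en-1-yl)-1-methyl-3-[(2Z)-6-methylhepta-2,5-dien-2-yl]cyclopent-3-en-1-ol (enol ether E/Z mixture) | COC(C)=CC[C@@H]1C(/C(C)=C\CC=C(C)C)=CC[C@]1(C)O | intermediate
25 | triethyl{[(1S,2R)-2-(3-methoxybut-2-en-1-yl)-1-methyl-3-[(2Z)-6-methylhepta-2,5-dien-2-yl]cyclopent-3-en-1-yl]oxy}silane | COC(C)=CC[C@@H]1C(/C(C)=C\CC=C(C)C)=CC[C@]1(C)O[Si](CC)(CC)CC | intermediate
26 | 4-[(1R,5S)-5-methyl-2-[(2Z)-6-methylhepta-2,5-dien-2-yl]-5-(triethylsilyloxy)cyclopent-2-en-1-yl]butan-2-one | CC(=O)CC[C@@H]1C(/C(C)=C\CC=C(C)C)=CC[C@]1(C)O[Si](CC)(CC)CC | intermediate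
27 | (2S,5S)-2-tert-butyl-5-{3-oxo-5-[(1R,5S)-5-methyl-2-[(2Z)-6-methylhepta-2,5-dien-2-yl]-5-(triethylsilyloxy)cyclopent-2-en-1-yl]pentyl}-1,3-dioxolan-4-one | O=C1O[C@@H](C(C)(C)C)O[C@H]1CCC(=O)CC[C@@H]2C(/C(C)=C\CC=C(C)C)=CC[C@]2(C)O[Si](CC)(CC)CC | intermediate
28 | (4S)-3,4-dihydroxy-2-{[(1R,5S)-5-methyl-2-[(2Z)-6-methylhepta-2,5-dien-2-yl]-5-(triethylsilyloxy)cyclopent-2-en-1-yl]methyl}cyclohex-2-en-1-one | O[C@H]1CCC(=O)C(C[C@@H]2C(/C(C)=C\CC=C(C)C)=CC[C@]2(C)O[Si](CC)(CC)CC)=C1O | intermediate
29 | (4S)-3-hydroxy-4-methoxy-2-{[(1R,5S)-5-methyl-2-[(2Z)-6-methylhepta-2,5-dien-2-yl]-5-(triethylsilyloxy)cyclopent-2-en-1-yl]methyl}cyclohex-2-en-1-one | CO[C@H]1CCC(=O)C(C[C@@H]2C(/C(C)=C\CC=C(C)C)=CC[C@]2(C)O[Si](CC)(CC)CC)=C1O | intermediate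
30 | (4S)-3-hydroxy-2-{[(1R,5S)-5-hydroxy-5-methyl-2-[(2Z)-6-methylhepta-2,5-dien-2-yl]cyclopent-2-en-1-yl]methyl}-4-methoxycyclohex-2-en-1-one | CO[C@H]1CCC(=O)C(C[C@@H]2C(/C(C)=C\CC=C(C)C)=CC[C@]2(C)O)=C1O | target

**Step count.** Total: 16 steps. Longest linear sequence: 11 steps (steps 5–11 and 13–16, from (S)-linalool).

**Steps most likely to fail**

1. Step 14 (proposed new method). What may go wrong: competing 1,2-addition of the enolate to the acylal carbonyl, anionic oligomerisation of the acceptor, and erosion of facial control if the dioxolanone enolate is reprotonated or epimerised before the ring closes. Fallback with known chemistry, setting out from 26 and returning at 28: the kinetic enolate of 26 (LiN(iPr)2, THF, −78 °C) is annulated with methyl acrylate by the established consecutive Michael–Claisen sequence to give 3-hydroxy-2-{[(1R,5S)-5-methyl-2-[(2Z)-6-methylhepta-2,5-dien-2-yl]-5-(triethylsilyloxy)cyclopent-2-en-1-yl]methyl}cyclohex-2-en-1-one F1. Its dianion (LiN(iPr)2, 2.2 equiv, THF, −78 °C) is then hydroxylated at C4 with enantiopure (camphorsulfonyl)oxaziridine, the antipode matched to the (4S) face being chosen in a test run. Stereocontrol is then by reagent instead of by the acetal ring and is expected to be weaker.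

2. Step 8. What may go wrong: slow addition of the acyl anion equivalent to the hindered β-carbon next to the quaternary centre, self-condensation of the enolisable aldehyde, and base-induced β-elimination of the lactone carboxylate from the β-acyloxy ketone product. Fallback by a neutral radical route, setting out from 15 and returning at 16: oxidation with NaClO2, NaH2PO4 and 2-methylbut-2-ene gives 3-[(2S)-2-methyl-5-oxo-2,5-dihydrofuran-2-yl]propanoic acid F2. PhSeSePh and PBu3 convert it into Se-phenyl 3-[(2S)-2-methyl-5-oxo-2,5-dihydrofuran-2-yl]propaneselenoate F3. Bu3SnH and AIBN in benzene at 80 °C then generate the acyl radical, which should cyclise 5-exo-trig onto the butenolide to give the same cis-fused keto lactone.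

3. Step 15. What may go wrong: loss of chemoselectivity through O- or C-methylation of the dionate, or epimerisation at C4 under the strongly basic conditions. Fallback by exhaustive methylation and hydrolytic unmasking, setting out from 28 and returning at 30: MeI and Ag2O (Purdie conditions) should give the two regioisomeric enol methyl ethers (4S)-3,4-dimethoxy-2-{[(1R,5S)-5-methyl-2-[(2Z)-6-methylhepta-2,5-dien-2-yl]-5-(triethylsilyloxy)cyclopent-2-en-1-yl]methyl}cyclohex-2-en-1-one F4 and (6S)-3,6-dimethoxy-2-{[(1R,5S)-5-methyl-2-[(2Z)-6-methylhepta-2,5-dien-2-yl]-5-(triethylsilyloxy)cyclopent-2-en-1-yl]methyl}cyclohex-2-en-1-one F5. The mixture is hydrolysed with 1 M HCl in THF at 0 to 23 °C, which cleaves both vinylogous esters and the silyl ether and leaves the C4 methyl ether.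

**Further compounds**

F1 | step 14 | 3-hydroxy-2-{[(1R,5S)-5-methyl-2-[(2Z)-6-methylhepta-2,5-dien-2-yl]-5-(triethylsilyloxy)cyclopent-2-en-1-yl]methyl}cyclohex-2-en-1-one | O=C1CCCC(O)=C1C[C@@H]2C(/C(C)=C\CC=C(C)C)=CC[C@]2(C)O[Si](CC)(CC)CC
F2 | step 8 | 3-[(2S)-2-methyl-5-oxo-2,5-dihydrofuran-2-yl]propanoic acid | OC(=O)CC[C@]1(C)OC(=O)C=C1
F3 | step 8 | Se-phenyl 3-[(2S)-2-methyl-5-oxo-2,5-dihydrofuran-2-yl]propaneselenoate | O=C(CC[C@]1(C)OC(=O)C=C1)[Se]c1ccccc1
F4 | step 15 | (4S)-3,4-dimethoxy-2-{[(1R,5S)-5-methyl-2-[(2Z)-6-methylhepta-2,5-dien-2-yl]-5-(triethylsilyloxy)cyclopent-2-en-1-yl]methyl}cyclohex-2-en-1-one | CO[C@H]1CCC(=O)C(C[C@@H]2C(/C(C)=C\CC=C(C)C)=CC[C@]2(C)O[Si](CC)(CC)CC)=C1OC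
F5 | step 15 | (6S)-3,6-dimethoxy-2-{[(1R,5S)-5-methyl-2-[(2Z)-6-methylhepta-2,5-dien-2-yl]-5-(triethylsilyloxy)cyclopent-2-en-1-yl]methyl}cyclohex-2-en-1-one | CO[C@H]1CCC(OC)=C(C[C@@H]2C(/C(C)=C\CC=C(C)C)=CC[C@]2(C)O[Si](CC)(CC)CC)C1=O
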